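| flask | starting material | partner | scavenger | remark | time |
|---|---|---|---|---|---|
| amber | 0.25 M | 1.5 equiv | 1 equiv | run made earlier |  |
| blue | 0.25 M | 6 equiv | 1 equiv | run made earlier |  |
| red | 0.38 M | 3 equiv | 1 equiv | run made earlier |  |
| flask | 0.25 M | 3.00 equiv | 1.00 equiv |  | 2.0 d |

- amber (time / h: starting material / %, tetra adduct / %): 6.00: 85.5, 0; 12.0: 73.7, 0; 20.0: 61.8, 0; 25.0: 56.1, 0; 30.0: 51.0, 0; 40.0: 42.4, 0.1
- blue (time / h: starting material / %, tetra adduct / %): 2.50: 75.9, 0.4; 8.00: 43.4, 0; 15.0: 21.7, 0.6; 20.0: 12.8, 0.1; 30.0: 5.4, 0.8; 40.0: 2.1, 1.6
- red (time / h: starting material / %, tetra adduct / %): 8.00: 53.1, 0; 15.0: 33.1, 0.5; 25.0: 17.2, 0.3; 30.0: 13.5, 0; 40.0: 6.8, 0.3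

(readings scatter by 0.3 percentage points)

- the earlier runs do not show how much of partner is bound; that part of a forecast is a guess

* part of the starting material that has reacted at 2.0 d
* share of the unused partner that is free and not bound as idle adduct, at 2.0 d

From early times the amber run loses starting material as a second-order reaction with partner, and its last reading, 42.4% left at 40.0 h, gives a rate constant of 0.0747 L mol⁻¹ h⁻¹. That constant times the starting concentration, the time and the partner equivalents in excess of one makes a pure number, the excess clock 1.79. The fraction of the charge left is then the excess divided by the partner equivalents times the exponential of the clock, less one: a pseudo-first-order decay corrected for spent partner.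

The flask starts as charged, and this reckoning of my own leaves 11.8% of its starting material at 2.0 d, so 88.2% reacted. The blue run, richer in partner, kept less starting material at 40.0 h than the amber run, 2.1% against 42.4%. The forecast says 88.2% and 90%, holding that “binding looks weak”.

The flask gives 88.1% and 99.8%. At 2.00 d it holds idle adduct at 9.78 × 10⁻⁴ M beside partner at 68.5% of its charge. Its excess clock at 1.00 d, 0.895, gives 68.5% reacted, and the flask has used 68.5% by then.

    starting material + partner → first product + released group (k = 0.0750 L mol⁻¹ h⁻¹)
    partner + first product → bis adduct + released group (k = 0.00290 L mol⁻¹ h⁻¹)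
    partner + bis adduct → tris adduct + released group (k = 0.0290 L mol⁻¹ h⁻¹)
    partner + tris adduct → tetra adduct + released group (k = 0.0370 L mol⁻¹ h⁻¹)
    partner + released group ⇌ idle adduct, settled at all times (K = 0.760 L mol⁻¹)
    scavenger + released group → scavenged by-product (k = 33.0 L mol⁻¹ h⁻¹)
    starting material + tetra adduct → side product (k = 0.110 L mol⁻¹ h⁻¹)

The neighbour flask with 0.750 equiv of partner, less than the starting material, has partner as limiting reagent and a negative clock, −0.224, which leaves 62.4%. Computed, that neighbour keeps 62.4% of its starting material, 37.6% reacted.

The earlier runs and the new flask are simulated for an exercise, and the scatter is random.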